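Readings and results are simulated for an exercise; the scatter is artificial.

In a one-step world G + Z → E, one Z buys one E, and that picture is where I started.

| flask | G | Z | temperature | remark | time | volume of the second phase over the first |
|---|---|---|---|---|---|---|
| violet | 0.019 M | 0.068 M | 20 °C | run made earlier |  |  |
| summer | 0.012 M | 0.0680 M | 20 °C |  | 25 h | 1.0 |
| autumn | 0.017 M | 0.0680 M | 20 °C |  | 25 h | 1.0 |
| winter | 0.017 M | 0.0150 M | 20 °C |  | 25 h | 1.0 |
| dawn | 0.060 M | 0.0250 M | −20 °C |  | 25 h | 1.0 |

- violet (time / h: E / %): 0.833: 48.9; 1.50: 71.1; 2.50: 81.1; 3.00: 80.1; 4.00: 80.3; 5.00: 80.6

(each reading ± 0.5 percentage points)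

- in the second phase: Z; everything else is in the first
- charges count per volume of the first phase; a concentration in a rate is the amount of a species over the volume of its own phase; every rate counts per litre of the first phase
- the earlier runs hold the two phases in the same ratio of volumes as the flask asked about
- the earlier runs do not show what temperature does; that part of a forecast is a guess
- a reading or a percentage of E counts all its forms, free or not

1. ranking by amount of E, in percent of the G charged, from high to low, at 25 h (summer / autumn / winter / dawn)
2. the amount of E, in percent of the G charged of the flask you put first, at 25 h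
3. the amount of E, in percent of the G charged of the flask you put last, at 25 h

1. On that picture E cannot pass c_Z/c_G of the G charged. In dawn, c_Z lies below c_G, which makes Z the limiting reagent there. So 41.7% is dawn's Z ceiling, the charge ratio c_Z/c_G read as the most E that its Z can pay for. Temperature does not appear in this ratio, so my guess about the cold never touched it.

2. The violet run left the one-step world. It held 3.58 Z per G, yet its last reading was 80.6%, so 19 percentage points of its G did not show as E.

3. Turned round, for dawn to escape last place, winter would have to end under dawn's ceiling. Winter's own ceiling is 88.2%, so it would have to fall short of that by 47 points, more than the violet run's shortfall.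

4. I therefore ranked the flasks by c_Z/c_G, with summer at 5.67 and autumn at 4.00 ahead of winter and dawn. I committed to summer above the violet reading and to dawn below its ceiling, which is a bound and not a value.

5. The forecast gave numbers instead: summer > autumn > winter > dawn, with 82% on top and 27% at the bottom, saying “Cooling probably slows it badly”.

6. The flasks gave summer > autumn > winter > dawn, with 87.9% on top and 38.7% at the bottom.

    D ⇌ Z, rate k1*([D] - [Z]/K1) per volume of the first phase (partition coefficient = 1.10, kL = 0.320 /h)
    G + D → E (k = 480 /M/h, Ea = 46.0 kJ/mol)
    2 G → X (k = 17.0 /M/h, Ea = 59.0 kJ/mol)
    G + E ⇌ Q, settled at all times (K = 83.0 /M, ΔH = −61.0 kJ/mol)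
    (constants at 20 °C)

In summer, the loss of 2 G to X and the drag of the transfer of Z to D acted together to hold E at 87.9%: with the first taken away E reached 100%, with the second 98.7%. Dawn stood 3.0 points under its ceiling at 25.0 h. Left until 250 h, dawn gave 41.7%, level with the ceiling. A neighbour like dawn but charged with 0.24 M of G has a ceiling of 10.4%, and it gave 10.4%.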